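**Retrosynthetic overview**
1. Last C–C bond: C2'–C3' (sp3–sp2). A B-alkyl Suzuki–Miyaura coupling joins the C13 chroman half (9-BBN adduct of 2-vinylchroman 9) to the C14 (E)-vinyl iodide 17, which already holds C9'(R), both E-trisubstituted olefins and the prenyl end.
2. Key disconnection: O1–C2 of the dihydropyran ring. A Pd-catalysed asymmetric allylic alkylation of the acyclic, achiral (Z)-phenol allyl carbonate 8 closes the only ring made in the route and sets the quaternary ether carbon C2 (O1/CH3/C3/C1'); the vinyl group it leaves on C2 is C1'=C2'.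
3. Carbonate 8 comes from iodophenol 3 and the C6 dienol 5 (aryl–C4 bond by diene hydroboration/Suzuki coupling; Z geometry bought with enynol 4).
4. Iodide 17 comes from pent-4-yn-1-ol: carboalumination/iodination (C3'=C4'), Wittig (C7'=C8'), Brown allylation (C9'), cross-metathesis (C11'=C12').
5. Ring order: the benzene ring is bought (2-methylhydroquinone); the pyran ring is formed in step 6; no ring is formed after that.

Key step: step 6

Locants: chroman O1, C2–C8a; side chain C1'–C13'.
Assumption (step 6): in this reaction class the sense of induction depends on both olefin geometry and ligand antipode; the pairing (Z)-8 with the (R,R)-ligand is taken to lead to (2S)-9. If a test run shows the opposite sense, the (S,S)-ligand is used and nothing else changes.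

**Route**

Step 1
Reactants: 1 2-methylbenzene-1,4-diol
Product: 2 2-methyl-4-{[tri(propan-2-yl)silyl]oxy}phenol
Conditions: TIPSCl (1.0 equiv), imidazole, DMF, 0 °C
Reagents that add atoms: chlorotri(propan-2-yl)silane (TIPSCl), CC(C)[Si](Cl)(C(C)C)C(C)C
Why: O-silylation under steric control should go mainly to the unhindered 4-OH, because the 1-OH is flanked by the ortho methyl group and the silyl chloride is bulky; the regioisomer and the bis-ether are removed by chromatography.

Step 2
Reactants: 2 2-methyl-4-{[tri(propan-2-yl)silyl]oxy}phenol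
Product: 3 2-iodo-6-methyl-4-{[tri(propan-2-yl)silyl]oxy}phenol
Conditions: NIS (1.05 equiv), TsOH (cat.), MeCN, 0 °C
Reagents that add atoms: N-iodosuccinimide, O=C1CCC(=O)N1I
Why: Electrophilic aromatic iodination is directed ortho to the free OH, and since the para position carries OTIPS and the other ortho position the methyl group, iodine should enter C6 only.

Step 3
Reactants: 4 (2Z)-3-methylpent-2-en-4-yn-1-ol
Product: 5 (2Z)-3-methylpenta-2,4-dien-1-ol
Conditions: H2 (1 atm), Lindlar catalyst, quinoline, Et2O, 0 °C, stopped after 1 equiv H2; used crude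
Reagents that add atoms: none
Why: Lindlar semihydrogenation should stop at the vinyl group and leave the trisubstituted Z-olefin and its geometry untouched.

Step 4
Reactants: 5 (2Z)-3-methylpenta-2,4-dien-1-ol; 3 2-iodo-6-methyl-4-{[tri(propan-2-yl)silyl]oxy}phenol
Product: 7 2-[(3Z)-5-hydroxy-3-methylpent-3-en-1-yl]-6-methyl-4-{[tri(propan-2-yl)silyl]oxy}phenol, via bis-9-BBN adduct 6 (not isolated)
Conditions: 5, 9-BBN (2.2 equiv), THF, 0 °C to rt; then 3, PdCl2(dppf) (5 mol%), AsPh3 (10 mol%), 3 M aq. K3PO4, DMF, rt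
Reagents that add atoms: none
Why: 9-BBN should borylate the OH (loss of H2) and hydroborate only the unsubstituted vinyl terminus of the diene (anti-Markovnikov, trisubstituted olefin inert), and the homoallylic B-alkyl-9-BBN should then undergo B-alkyl Suzuki–Miyaura coupling with the aryl iodide with the Z-olefin retained.

Step 5
Reactants: 7 2-[(3Z)-5-hydroxy-3-methylpent-3-en-1-yl]-6-methyl-4-{[tri(propan-2-yl)silyl]oxy}phenol
Product: 8 (2Z)-5-(2-hydroxy-3-methyl-5-{[tri(propan-2-yl)silyl]oxy}phenyl)-3-methylpent-2-en-1-yl methyl carbonate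
Conditions: ClCO2Me (1.05 equiv), pyridine, CH2Cl2, −20 °C
Reagents that add atoms: methyl chloroformate, COC(=O)Cl
Why: Chemoselective O-acylation should take place at the primary allylic alcohol, which reacts much faster with the chloroformate under pyridine than the phenol flanked by two ortho alkyl groups.

Step 6
Reactants: 8 (2Z)-5-(2-hydroxy-3-methyl-5-{[tri(propan-2-yl)silyl]oxy}phenyl)-3-methylpent-2-en-1-yl methyl carbonate
Product: 9 {[(2S)-2-ethenyl-2,8-dimethyl-3,4-dihydro-2H-chromen-6-yl]oxy}tri(propan-2-yl)silane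
Conditions: Pd2(dba)3·CHCl3 (2 mol%), (R,R)-DACH-phenyl ligand [(1R,2R)-N,N'-bis(2-diphenylphosphanylbenzoyl)cyclohexane-1,2-diamine] (6 mol%), AcOH (1 equiv), CH2Cl2 (0.05 M), rt
Reagents that add atoms: none
Why: Pd(0) ionises the allylic carbonate (CO2 and methoxide leave, the latter buffered by AcOH) to a cationic η3-allyl complex in which the Z geometry places the arylethyl tether anti and the methyl group syn, and the free C8a phenol then attacks the disubstituted allyl terminus on the face opposite to Pd. The closest known reaction type is the Pd-catalysed asymmetric allylic alkylation (Tsuji–Trost type) of phenol allyl carbonates to 2-vinylchromans, which includes trisubstituted olefins that give a tetrasubstituted C2. The pyran ring closes by 6-exo attack of O1 on C2 (O1–C2 bond); attack at the CH2 terminus would need an eight-membered ring and is not expected. C2 is set by the chiral pocket of the ligand under Curtin–Hammett conditions: the two diastereomeric π-allyl complexes (Pd on either face) should interconvert by η3–η1–η3 through the unsubstituted CH2 terminus faster than they cyclise, so both are funnelled through the faster-cyclising one to (2S)-9. The step needs geometric purity, because syn/anti exchange at the disubstituted terminus is slow and the E series would enter the other set of π-allyl complexes; this is secured by the Z-enynol 4 and the stereoretentive steps 3 to 5. It also needs a single nucleophile, which the TIPS ether on O6 secures.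

Step 7
Reactants: 10 pent-4-yn-1-ol
Product: 12 (4E)-5-iodo-4-methylpent-4-en-1-ol, via alkenylalane 11 (not isolated)
Conditions: Me3Al (3 equiv), Cp2ZrCl2 (0.25 equiv), CH2Cl2, 0 °C to rt; then I2, THF, −30 to 0 °C; aq. K2CO3
Reagents that add atoms: trimethylaluminium, C[Al](C)C; iodine, II
Why: Negishi Zr-catalysed carboalumination adds Me and Al syn across the terminal alkyne with Me on the internal carbon, and iodinolysis of the C–Al bond with retention should give the (E)-vinyl iodide only.

Step 8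
Reactants: 12 (4E)-5-iodo-4-methylpent-4-en-1-ol
Product: 13 (4E)-5-iodo-4-methylpent-4-enal
Conditions: Dess–Martin periodinane (1.2 equiv), CH2Cl2, 0 °C to rt
Reagents that add atoms: none
Why: Dess–Martin oxidation should take the primary alcohol to the aldehyde without over-oxidation and without touching the vinyl iodide.

Step 9
Reactants: 13 (4E)-5-iodo-4-methylpent-4-enal
Product: 14 (2E,6E)-7-iodo-2,6-dimethylhepta-2,6-dienal
Conditions: Ph3P=C(CH3)CHO (1.15 equiv), toluene, 80 °C
Reagents that add atoms: 2-(triphenyl-λ5-phosphanylidene)propanal, CC(C=O)=P(c1ccccc1)(c1ccccc1)c1ccccc1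
Why: Wittig olefination with the stabilised α-methyl ylide should give the (E)-trisubstituted enal, and the conjugated product is much less reactive towards the ylide than the aliphatic aldehyde.

Step 10
Reactants: 14 (2E,6E)-7-iodo-2,6-dimethylhepta-2,6-dienal
Product: 16 (4R,5E,9E)-10-iodo-5,9-dimethyldeca-1,5,9-trien-4-ol, via diisopinocampheylborinate 15 (not isolated)
Conditions: (+)-Ipc2B(allyl) (1.2 equiv, 1 M in pentane), Et2O, −78 °C; then 3 M NaOH, 30% H2O2, 0 °C to rt
Reagents that add atoms: (+)-B-allyldiisopinocampheylborane, C=CCB([C@H]1C[C@H]2C[C@@H]([C@@H]1C)C2(C)C)[C@H]1C[C@H]2C[C@@H]([C@@H]1C)C2(C)C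
Why: Brown allylboration passes through a chair six-membered transition state in which the isopinocampheyl groups of the (+)-reagent should direct the allyl group to the aldehyde face that gives the (4R)-alcohol (the sense that gives (R)-1-phenylbut-3-en-1-ol from benzaldehyde), with 1,2-addition only, and the oxidative work-up cleaves the borinate.

Step 11
Reactants: 16 (4R,5E,9E)-10-iodo-5,9-dimethyldeca-1,5,9-trien-4-ol
Product: 17 (5R,6E,10E)-11-iodo-2,6,10-trimethylundeca-2,6,10-trien-5-ol
Conditions: 2-methylbut-2-ene (excess), Grubbs II catalyst (5 mol%), CH2Cl2, 40 °C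
Reagents that add atoms: 2-methylbut-2-ene, CC=C(C)C
Why: Olefin cross-metathesis with excess 2-methylbut-2-ene should turn the monosubstituted vinyl end into the isopropylidene (prenyl) terminus with loss of propene, while the two trisubstituted olefins (one of them the vinyl iodide) stay out of the metathesis and C5 is not touched.

Step 12
Reactants: 9 {[(2S)-2-ethenyl-2,8-dimethyl-3,4-dihydro-2H-chromen-6-yl]oxy}tri(propan-2-yl)silane; 17 (5R,6E,10E)-11-iodo-2,6,10-trimethylundeca-2,6,10-trien-5-ol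
Product: 19 (5R,6E,10E)-13-[(2R)-2,8-dimethyl-6-{[tri(propan-2-yl)silyl]oxy}-3,4-dihydro-2H-chromen-2-yl]-2,6,10-trimethyltrideca-2,6,10-trien-5-ol, via B-alkyl-9-BBN 18 (not isolated)
Conditions: 9, 9-BBN (1.3 equiv), THF, 0 °C to rt; then H2O, Cs2CO3 (3 equiv), 17, PdCl2(dppf) (5 mol%), AsPh3 (10 mol%), DMF, rt
Reagents that add atoms: none
Why: 9-BBN should hydroborate the only monosubstituted olefin at its terminus (boron ends γ to O1, so no β-alkoxy elimination), and the B-alkyl-9-BBN should couple with the (E)-vinyl iodide by B-alkyl Suzuki–Miyaura coupling with retention of olefin geometry to form C2'–C3', the free secondary alcohol and the trisubstituted olefins being tolerated and neither stereocentre being touched.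

Step 13
Reactants: 19 (5R,6E,10E)-13-[(2R)-2,8-dimethyl-6-{[tri(propan-2-yl)silyl]oxy}-3,4-dihydro-2H-chromen-2-yl]-2,6,10-trimethyltrideca-2,6,10-trien-5-ol
Product: 20 sargachromanol C [(2R)-2-[(3E,7E,9R)-9-hydroxy-4,8,12-trimethyltrideca-3,7,11-trien-1-yl]-2,8-dimethyl-3,4-dihydro-2H-chromen-6-ol]
Conditions: TBAF (1.5 equiv), AcOH (1.5 equiv), THF, 0 °C to rt, under argon
Reagents that add atoms: none
Why: Fluoride should cleave the aryl silyl ether through Si–F bond formation, and the acetic acid buffer keeps the oxidation-prone chromanol from standing as a free phenoxide, while the allylic alcohol and the olefins are not affected.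

**Compound list**
1 | 2-methylbenzene-1,4-diol | Cc1cc(O)ccc1O | starting material
2 | 2-methyl-4-{[tri(propan-2-yl)silyl]oxy}phenol | Cc1cc(O[Si](C(C)C)(C(C)C)C(C)C)ccc1O | intermediate
3 | 2-iodo-6-methyl-4-{[tri(propan-2-yl)silyl]oxy}phenol | Cc1cc(O[Si](C(C)C)(C(C)C)C(C)C)cc(I)c1O | intermediate
4 | (2Z)-3-methylpent-2-en-4-yn-1-ol | C#C/C(C)=C\CO | starting material
5 | (2Z)-3-methylpenta-2,4-dien-1-ol | C=C/C(C)=C\CO | intermediate
6 | 9-[(3Z)-5-(9-borabicyclo[3.3.1]nonan-9-yloxy)-3-methylpent-3-en-1-yl]-9-borabicyclo[3.3.1]nonane | C/C(CCB1C2CCCC1CCC2)=C/COB1C2CCCC1CCC2 | intermediate (not isolated)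
7 | 2-[(3Z)-5-hydroxy-3-methylpent-3-en-1-yl]-6-methyl-4-{[tri(propan-2-yl)silyl]oxy}phenol | Cc1cc(O[Si](C(C)C)(C(C)C)C(C)C)cc(CC/C(C)=C\CO)c1O | intermediate
8 | (2Z)-5-(2-hydroxy-3-methyl-5-{[tri(propan-2-yl)silyl]oxy}phenyl)-3-methylpent-2-en-1-yl methyl carbonate | COC(=O)OC/C=C(/C)CCc1cc(O[Si](C(C)C)(C(C)C)C(C)C)cc(C)c1O | intermediate
9 | {[(2S)-2-ethenyl-2,8-dimethyl-3,4-dihydro-2H-chromen-6-yl]oxy}tri(propan-2-yl)silane | C=C[C@]1(C)CCc2cc(O[Si](C(C)C)(C(C)C)C(C)C)cc(C)c2O1 | intermediate
10 | pent-4-yn-1-ol | C#CCCCO | starting material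
11 | [(1E)-5-(dimethylalumanyloxy)-2-methylpent-1-en-1-yl]dimethylalumane | C[Al](C)OCCC/C(C)=C/[Al](C)C | intermediate (not isolated)
12 | (4E)-5-iodo-4-methylpent-4-en-1-ol | OCCC/C(C)=C/I | intermediate
13 | (4E)-5-iodo-4-methylpent-4-enal | O=CCC/C(C)=C/I | intermediate
14 | (2E,6E)-7-iodo-2,6-dimethylhepta-2,6-dienal | O=C/C(C)=C/CC/C(C)=C/I | intermediate
15 | (4R,5E,9E)-10-iodo-5,9-dimethyldeca-1,5,9-trien-4-yl diisopinocampheylborinate | C=CC[C@@H](OB([C@H]1C[C@H]2C[C@@H]([C@@H]1C)C2(C)C)[C@H]1C[C@H]2C[C@@H]([C@@H]1C)C2(C)C)/C(C)=C/CC/C(C)=C/I | intermediate (not isolated)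
16 | (4R,5E,9E)-10-iodo-5,9-dimethyldeca-1,5,9-trien-4-ol | C=CC[C@@H](O)/C(C)=C/CC/C(C)=C/I | intermediate
17 | (5R,6E,10E)-11-iodo-2,6,10-trimethylundeca-2,6,10-trien-5-ol | CC(C)=CC[C@@H](O)/C(C)=C/CC/C(C)=C/I | intermediate
18 | 9-{2-[(2R)-2,8-dimethyl-6-{[tri(propan-2-yl)silyl]oxy}-3,4-dihydro-2H-chromen-2-yl]ethyl}-9-borabicyclo[3.3.1]nonane | B1(CC[C@]2(C)CCc3cc(O[Si](C(C)C)(C(C)C)C(C)C)cc(C)c3O2)C2CCCC1CCC2 | intermediate (not isolated)
19 | (5R,6E,10E)-13-[(2R)-2,8-dimethyl-6-{[tri(propan-2-yl)silyl]oxy}-3,4-dihydro-2H-chromen-2-yl]-2,6,10-trimethyltrideca-2,6,10-trien-5-ol | CC(C)=CC[C@@H](O)/C(C)=C/CC/C(C)=C/CC[C@]1(C)CCc2cc(O[Si](C(C)C)(C(C)C)C(C)C)cc(C)c2O1 | intermediate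
20 | sargachromanol C, (2R)-2-[(3E,7E,9R)-9-hydroxy-4,8,12-trimethyltrideca-3,7,11-trien-1-yl]-2,8-dimethyl-3,4-dihydro-2H-chromen-6-ol | CC(C)=CC[C@@H](O)/C(C)=C/CC/C(C)=C/CC[C@]1(C)CCc2cc(O)cc(C)c2O1 | target

**Step count**
Total steps: 13. Longest linear sequence: 7 steps (1 to 20 through steps 1, 2, 4, 5, 6, 12, 13; the side-chain branch from 10 through steps 7 to 13 is also 7 steps).

**Steps most likely to fail**

1. Step 6. The risk is poor facial discrimination between the two equilibrating π-allyl complexes, or the opposite sense of induction. This cannot be repaired later, because the C2 epimer of the final product is a remote diastereomer that should not separate. The fallback sets out from 7 and comes back at 9. Sharpless asymmetric epoxidation of the Z-allylic alcohol 7 (Ti(OiPr)4, L-(+)-diethyl tartrate, t-BuOOH, 4 Å molecular sieves, CH2Cl2, −20 °C) should give the epoxy alcohol [(2S,3R)-3-{2-[2-hydroxy-3-methyl-5-{[tri(propan-2-yl)silyl]oxy}phenyl]ethyl}-3-methyloxiran-2-yl]methanol F1, with the facial sense that holds for nerol. The phenol should then open the epoxide at the tertiary carbon in a 6-exo mode with inversion (CSA cat., CH2Cl2) to the diol (1S)-1-[(2S)-2,8-dimethyl-6-{[tri(propan-2-yl)silyl]oxy}-3,4-dihydro-2H-chromen-2-yl]ethane-1,2-diol F2, whose C2 already has the arrangement of 9. 1,1'-Thiocarbonyldiimidazole should give the cyclic thiocarbonate (4S)-4-[(2S)-2,8-dimethyl-6-{[tri(propan-2-yl)silyl]oxy}-3,4-dihydro-2H-chromen-2-yl]-1,3-dioxolane-2-thione F3, and Corey–Winter olefination (P(OMe)3, 110 °C) should give 9.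

2. Step 12. The risk is slow transmetalation of the alkylborane close to the quaternary centre, so that deiodination of 17 or loss of the aryl silyl ether in the aqueous base competes with coupling. The fallback sets out from 9 (with 17) and comes back at 20. The borane 18 is oxidised instead (NaOH, H2O2) to the alcohol 2-[(2S)-2,8-dimethyl-6-{[tri(propan-2-yl)silyl]oxy}-3,4-dihydro-2H-chromen-2-yl]ethan-1-ol F4. Appel iodination (I2, PPh3, imidazole) should give the iodide {[(2S)-2-(2-iodoethyl)-2,8-dimethyl-3,4-dihydro-2H-chromen-6-yl]oxy}tri(propan-2-yl)silane F5, and zinc insertion (Zn dust, LiCl, THF) the alkylzinc iodide {2-[(2S)-2,8-dimethyl-6-{[tri(propan-2-yl)silyl]oxy}-3,4-dihydro-2H-chromen-2-yl]ethyl}(iodo)zinc F6. Iodide 17 is silylated (TBSCl, imidazole, DMF) to tert-butyl{[(5R,6E,10E)-11-iodo-2,6,10-trimethylundeca-2,6,10-trien-5-yl]oxy}dimethylsilane F7. Negishi coupling of F6 with F7 (PdCl2(dppf), THF, rt) should give the bis-silyl ether tert-butyl{[(5R,6E,10E)-13-[(2R)-2,8-dimethyl-6-{[tri(propan-2-yl)silyl]oxy}-3,4-dihydro-2H-chromen-2-yl]-2,6,10-trimethyltrideca-2,6,10-trien-5-yl]oxy}dimethylsilane F8, and TBAF should remove both silyl groups to give 20.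

3. Step 4. The risk is hydroboration of the conjugated dienol at the wrong position (internal or 1,4-addition), or a sluggish coupling of the electron-rich ortho-iodophenoxide. The fallback sets out from 3 and comes back at 7; it moves the boron to the aryl side and forms the CH2–C(olefin) bond instead of the aryl–CH2 bond. Suzuki vinylation of 3 (potassium vinyltrifluoroborate, PdCl2(dppf), Cs2CO3, THF/H2O) should give 2-ethenyl-6-methyl-4-{[tri(propan-2-yl)silyl]oxy}phenol F9. 9-BBN (2.2 equiv) should add to the styrene terminus and borylate the phenol, giving the bis-9-BBN adduct 9-[2-(2-(9-borabicyclo[3.3.1]nonan-9-yloxy)-3-methyl-5-{[tri(propan-2-yl)silyl]oxy}phenyl)ethyl]-9-borabicyclo[3.3.1]nonane F10. B-alkyl Suzuki–Miyaura coupling of F10 with (2Z)-3-iodobut-2-en-1-ol F11 (made from but-2-yn-1-ol by Red-Al, then I2) under the conditions of step 4 should give 7 with the Z geometry carried over from F11.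

**Further compounds**
F1 | step 6 | [(2S,3R)-3-{2-[2-hydroxy-3-methyl-5-{[tri(propan-2-yl)silyl]oxy}phenyl]ethyl}-3-methyloxiran-2-yl]methanol | OC[C@@H]1O[C@]1(C)CCc1cc(O[Si](C(C)C)(C(C)C)C(C)C)cc(C)c1O
F2 | step 6 | (1S)-1-[(2S)-2,8-dimethyl-6-{[tri(propan-2-yl)silyl]oxy}-3,4-dihydro-2H-chromen-2-yl]ethane-1,2-diol | OC[C@H](O)[C@]1(C)CCc2cc(O[Si](C(C)C)(C(C)C)C(C)C)cc(C)c2O1
F3 | step 6 | (4S)-4-[(2S)-2,8-dimethyl-6-{[tri(propan-2-yl)silyl]oxy}-3,4-dihydro-2H-chromen-2-yl]-1,3-dioxolane-2-thione | S=C1OC[C@H](O1)[C@]1(C)CCc2cc(O[Si](C(C)C)(C(C)C)C(C)C)cc(C)c2O1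
F4 | step 12 | 2-[(2S)-2,8-dimethyl-6-{[tri(propan-2-yl)silyl]oxy}-3,4-dihydro-2H-chromen-2-yl]ethan-1-ol | OCC[C@]1(C)CCc2cc(O[Si](C(C)C)(C(C)C)C(C)C)cc(C)c2O1
F5 | step 12 | {[(2S)-2-(2-iodoethyl)-2,8-dimethyl-3,4-dihydro-2H-chromen-6-yl]oxy}tri(propan-2-yl)silane | ICC[C@]1(C)CCc2cc(O[Si](C(C)C)(C(C)C)C(C)C)cc(C)c2O1
F6 | step 12 | {2-[(2S)-2,8-dimethyl-6-{[tri(propan-2-yl)silyl]oxy}-3,4-dihydro-2H-chromen-2-yl]ethyl}(iodo)zinc | I[Zn]CC[C@]1(C)CCc2cc(O[Si](C(C)C)(C(C)C)C(C)C)cc(C)c2O1
F7 | step 12 | tert-butyl{[(5R,6E,10E)-11-iodo-2,6,10-trimethylundeca-2,6,10-trien-5-yl]oxy}dimethylsilane | CC(C)=CC[C@@H](O[Si](C)(C)C(C)(C)C)/C(C)=C/CC/C(C)=C/I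
F8 | step 12 | tert-butyl{[(5R,6E,10E)-13-[(2R)-2,8-dimethyl-6-{[tri(propan-2-yl)silyl]oxy}-3,4-dihydro-2H-chromen-2-yl]-2,6,10-trimethyltrideca-2,6,10-trien-5-yl]oxy}dimethylsilane | CC(C)=CC[C@@H](O[Si](C)(C)C(C)(C)C)/C(C)=C/CC/C(C)=C/CC[C@]1(C)CCc2cc(O[Si](C(C)C)(C(C)C)C(C)C)cc(C)c2O1
F9 | step 4 | 2-ethenyl-6-methyl-4-{[tri(propan-2-yl)silyl]oxy}phenol | Cc1cc(O[Si](C(C)C)(C(C)C)C(C)C)cc(C=C)c1O
F10 | step 4 | 9-[2-(2-(9-borabicyclo[3.3.1]nonan-9-yloxy)-3-methyl-5-{[tri(propan-2-yl)silyl]oxy}phenyl)ethyl]-9-borabicyclo[3.3.1]nonane | Cc1cc(O[Si](C(C)C)(C(C)C)C(C)C)cc(CCB2C3CCCC2CCC3)c1OB1C2CCCC1CCC2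
F11 | step 4 | (2Z)-3-iodobut-2-en-1-ol | C/C(I)=C/CO
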